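The α‑methylene‑γ‑butyrolactone (ring B) is disconnected across the lactone O–C6 and C11–C7 bonds to 2‑bromoacrylic acid and an acyclic (E,E)‑diene C4=C5–C6=C7 that already carries C8 (R) and both side arms. The key step, a palladium‑catalysed heteroannulation, exploits the C4=C5 alkene flanking C6 in ring A: carbopalladation at C7 leaves an allylpalladium unit over C6–C5–C4 that the carboxylate closes at C6, delivering in one operation the complete exo‑methylene lactone, both ring‑fusion stereocentres under control of C8, and the C4=C5 alkene. Ring‑closing metathesis at C1=C10 then forms the ten‑membered ring A, followed by oxidation at C14 and desilylation.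

Key step: step 8

Remark: atoms carry germacrane numbers (ring A = carbocycle C1–C10; ring B = lactone O1–C12(=O)–C11(=C13H2)–C7–C6; C14 = formyl carbon on C10; C15 = hydroxymethyl carbon on C4; O8 = ester oxygen on C8), and compounds 1, 2, 4, 9, 15 and 19 are taken as catalogue materials.

Step 1
Reactants: 1 triethyl phosphonoacetate; 2 (2E)-5-bromopent-2-ene
Product: 3 ethyl (5E)-2-(diethoxyphosphoryl)hept-5-enoate
Conditions: NaH, DMF, 0 °C; then 2, 60 °C
Reagents that add atoms: none
Why: Malonate-type SN2 C-alkylation of the sodium phosphonoacetate anion with the primary homoallylic bromide gives the α-substituted phosphonate; its α-stereocentre is racemic and disappears in step 2.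

Step 2
Reactants: 3 ethyl (5E)-2-(diethoxyphosphoryl)hept-5-enoate; 4 (2E)-4,4-dimethoxybut-2-enal
Product: 5 ethyl (2E,4E)-6,6-dimethoxy-2-[(3E)-pent-3-en-1-yl]hexa-2,4-dienoate
Conditions: NaH, THF, 0 °C; then 4, −20 °C → rt
Reagents that add atoms: none
Why: Horner–Wadsworth–Emmons olefination of the enal with the stabilised α-branched phosphonate anion should give the (2E)-trisubstituted enoate (ester trans to the β-substituent), which fixes the later C4=C5 geometry with C15 trans to C6; any minor (2Z) isomer is removed by chromatography.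

Step 3
Reactants: 5 ethyl (2E,4E)-6,6-dimethoxy-2-[(3E)-pent-3-en-1-yl]hexa-2,4-dienoate
Product: 7 (2E,4E,8E)-5-(hydroxymethyl)deca-2,4,8-trienal, via dienol acetal 6 (not isolated)
Conditions: i-Bu2AlH (2.5 equiv), CH2Cl2, −78 °C; then 1 M aq HCl, THF, 0 °C
Reagents that add atoms: water, O
Why: Hydride 1,2-reduction of the conjugated ester by i-Bu2AlH at low temperature gives allylic alcohol 6, and the acidic work-up hydrolyses the vinylogous dimethyl acetal to the conjugated aldehyde without changing the alkene geometries.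

Step 4
Reactants: 7 (2E,4E,8E)-5-(hydroxymethyl)deca-2,4,8-trienal
Product: 8 (2E,4E,8E)-5-{[(tert-butyldiphenylsilyl)oxy]methyl}deca-2,4,8-trienal
Conditions: t-BuPh2SiCl, imidazole, CH2Cl2, 0 °C → rt
Reagents that add atoms: tert-butyl(chloro)diphenylsilane, CC(C)(C)[Si](Cl)(c1ccccc1)c1ccccc1
Why: Imidazole-promoted silyl ether formation masks the primary allylic O15 with a group that survives every later step up to the last one.

Step 5
Reactants: 9 2-methylprop-2-en-1-ol
Product: 12 tributyl(2-{[(triethylsilyl)oxy]methyl}prop-2-en-1-yl)stannane, via dilithiated methallyl alcohol 10 (not isolated), via lithium stannylalkoxide 11 (not isolated)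
Conditions: n-BuLi (2.2 equiv), TMEDA, Et2O/THF, 0 °C → rt; Bu3SnCl (1.0 equiv), −78 °C; then Et3SiCl, −78 °C → rt
Reagents that add atoms: tributyltin chloride, CCCC[Sn](Cl)(CCCC)CCCC; chlorotriethylsilane, CC[Si](Cl)(CC)CC
Why: Alkoxide-directed allylic lithiation gives the C,O-dilithio species, whose carbanion is stannylated first (substitution at tin) before the remaining alkoxide is silylated in the same flask.

Step 6
Reactants: 8 (2E,4E,8E)-5-{[(tert-butyldiphenylsilyl)oxy]methyl}deca-2,4,8-trienal; 12 tributyl(2-{[(triethylsilyl)oxy]methyl}prop-2-en-1-yl)stannane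
Product: 13 (4R,5E,7E,11E)-8-{[(tert-butyldiphenylsilyl)oxy]methyl}-2-{[(triethylsilyl)oxy]methyl}trideca-1,5,7,11-tetraen-4-ol
Conditions: (R)-1,1'-bi-2-naphthol (20 mol %), Ti(Oi-Pr)4 (10 mol %), 4 Å molecular sieves, CH2Cl2, −20 °C; aq NaHCO3 work-up
Reagents that add atoms: none
Why: Keck asymmetric allylation, in which the (R)-binaphthol–titanium Lewis acid activates the aldehyde and the allylstannane adds to its Re face through an open transition state, should set C8 as R by reagent control.

Step 7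
Reactants: 13 (4R,5E,7E,11E)-8-{[(tert-butyldiphenylsilyl)oxy]methyl}-2-{[(triethylsilyl)oxy]methyl}trideca-1,5,7,11-tetraen-4-ol
Product: 14 (4R,5E,7E,11E)-8-{[(tert-butyldiphenylsilyl)oxy]methyl}-4-[(4-methoxybenzyl)oxy]-2-{[(triethylsilyl)oxy]methyl}trideca-1,5,7,11-tetraene
Conditions: NaH, 4-MeOC6H4CH2Cl, n-Bu4NI (cat.), THF/DMF, 0 °C → rt
Reagents that add atoms: 4-methoxybenzyl chloride, COc1ccc(CCl)cc1
Why: Williamson etherification of the sodium alkoxide puts an ether on O8 that, unlike an ester, cannot be ionised by zerovalent palladium in step 8 and can later be removed oxidatively beside two silyl ethers.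

Step 8
Reactants: 14 (4R,5E,7E,11E)-8-{[(tert-butyldiphenylsilyl)oxy]methyl}-4-[(4-methoxybenzyl)oxy]-2-{[(triethylsilyl)oxy]methyl}trideca-1,5,7,11-tetraene; 15 2-bromoprop-2-enoic acid
Product: 17 (4R,5R)-5-[(1E,5E)-2-{[(tert-butyldiphenylsilyl)oxy]methyl}hepta-1,5-dien-1-yl]-4-[(1R)-1-[(4-methoxybenzyl)oxy]-3-{[(triethylsilyl)oxy]methyl}but-3-en-1-yl]-3-methylideneoxolan-2-one, via allylpalladium carboxylate 16 (not isolated)
Conditions: Pd(OAc)2 (10 mol %), n-Bu4NCl (1 equiv), NaHCO3 (3 equiv), DMF, 70 °C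
Reagents that add atoms: none
Why: Zerovalent palladium formed from Pd(OAc)2 adds oxidatively into the C–Br bond of 15, the alkenylpalladium carboxylate adds syn across C6=C7 with the new C11–C7 bond at the less substituted diene terminus, and the resulting allylpalladium carboxylate 16 (C6–C5–C4) closes by C–O bond formation at C6 and releases zerovalent palladium. The closest known reaction type is the Larock heteroannulation of 1,3-dienes with aryl or alkenyl halides that carry a carboxylic acid. Ring B closes in the 5-exo mode by attack of the carboxylate oxygen on the allyl terminus C6, since attack at the tertiary C4 would need a seven-membered ring. C7 (R) is controlled by C8: with H8 in the diene plane to minimise allylic strain, palladium and the alkenyl group approach the face anti to the C8–O bond, as OsO4 and dienophiles do with allylic ethers; C6 (R) is controlled thermodynamically, because syn/anti equilibration of 16 and reversible ionisation of the allylic lactone by zerovalent palladium funnel to the trans-4,5-disubstituted lactone. The step needs chemoselectivity for the conjugated diene over the isolated 1,2- and 1,1-disubstituted alkenes (only the diene gives a stabilised allyl complex), regioselectivity for C7 over the fully substituted C4, and retention of the C4=C5 geometry, which should hold because palladium does not migrate to the tertiary C4 terminus.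

Step 9
Reactants: 17 (4R,5R)-5-[(1E,5E)-2-{[(tert-butyldiphenylsilyl)oxy]methyl}hepta-1,5-dien-1-yl]-4-[(1R)-1-[(4-methoxybenzyl)oxy]-3-{[(triethylsilyl)oxy]methyl}but-3-en-1-yl]-3-methylideneoxolan-2-one
Product: 18 (4R,5R)-5-[(1E,5E)-2-{[(tert-butyldiphenylsilyl)oxy]methyl}hepta-1,5-dien-1-yl]-4-[(1R)-1-hydroxy-3-{[(triethylsilyl)oxy]methyl}but-3-en-1-yl]-3-methylideneoxolan-2-one
Conditions: DDQ, CH2Cl2/aq phosphate buffer (pH 7), 0 °C
Reagents that add atoms: none
Why: Oxidative cleavage of the 4-methoxybenzyl ether by DDQ (hydride abstraction at the electron-rich benzylic position, hydrolysis of the oxocarbenium ion) frees O8 under neutral buffered conditions that leave the silyl ethers and alkenes in place and should not promote migration of the lactone to O8.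

Step 10
Reactants: 18 (4R,5R)-5-[(1E,5E)-2-{[(tert-butyldiphenylsilyl)oxy]methyl}hepta-1,5-dien-1-yl]-4-[(1R)-1-hydroxy-3-{[(triethylsilyl)oxy]methyl}but-3-en-1-yl]-3-methylideneoxolan-2-one; 19 (2S)-2-methylbutanoic acid
Product: 20 (1R)-1-[(2R,3R)-2-[(1E,5E)-2-{[(tert-butyldiphenylsilyl)oxy]methyl}hepta-1,5-dien-1-yl]-4-methylidene-5-oxooxolan-3-yl]-3-{[(triethylsilyl)oxy]methyl}but-3-en-1-yl (2S)-2-methylbutanoate
Conditions: N,N'-dicyclohexylcarbodiimide, 4-(dimethylamino)pyridine (cat.), CH2Cl2, 0 °C → rt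
Reagents that add atoms: none
Why: Steglich esterification (carbodiimide activation, acyl transfer by 4-(dimethylamino)pyridine) acylates O8 with retention at C8 and, at low temperature, without epimerising the acid α-stereocentre.

Step 11
Reactants: 20 (1R)-1-[(2R,3R)-2-[(1E,5E)-2-{[(tert-butyldiphenylsilyl)oxy]methyl}hepta-1,5-dien-1-yl]-4-methylidene-5-oxooxolan-3-yl]-3-{[(triethylsilyl)oxy]methyl}but-3-en-1-yl (2S)-2-methylbutanoate
Product: 21 (3aR,4R,6E,10E,11aR)-10-{[(tert-butyldiphenylsilyl)oxy]methyl}-3-methylidene-2-oxo-6-{[(triethylsilyl)oxy]methyl}-2,3,3a,4,5,8,9,11a-octahydrocyclodeca[b]furan-4-yl (2S)-2-methylbutanoate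
Conditions: second-generation Grubbs catalyst (10 mol %), toluene (1 mM), 80 °C
Reagents that add atoms: none
Why: Ring-closing metathesis, in which the ruthenium alkylidene loads on the 1,2-disubstituted propenyl end and closes on the electron-neutral 1,1-disubstituted C10 alkene with loss of propene, should give the ring-cis (E) trisubstituted C1=C10 alkene dictated by the ten-membered ring, the conjugated exo-methylene and the trisubstituted C4=C5 alkene being much less reactive.

Step 12
Reactants: 21 (3aR,4R,6E,10E,11aR)-10-{[(tert-butyldiphenylsilyl)oxy]methyl}-3-methylidene-2-oxo-6-{[(triethylsilyl)oxy]methyl}-2,3,3a,4,5,8,9,11a-octahydrocyclodeca[b]furan-4-yl (2S)-2-methylbutanoate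
Product: 22 (3aR,4R,6E,10E,11aR)-10-{[(tert-butyldiphenylsilyl)oxy]methyl}-6-formyl-3-methylidene-2-oxo-2,3,3a,4,5,8,9,11a-octahydrocyclodeca[b]furan-4-yl (2S)-2-methylbutanoate
Conditions: (COCl)2, DMSO, CH2Cl2, −78 → −40 °C; then Et3N, −78 → 0 °C
Reagents that add atoms: none
Why: Swern oxidation applied directly to the primary triethylsilyl ether: the chlorosulfonium reagent exchanges the Et3Si group for the alkoxysulfonium unit and Et3N-induced elimination gives the conjugated C14 aldehyde, while the bulkier tert-butyldiphenylsilyl ether is inert.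

Step 13
Reactants: 22 (3aR,4R,6E,10E,11aR)-10-{[(tert-butyldiphenylsilyl)oxy]methyl}-6-formyl-3-methylidene-2-oxo-2,3,3a,4,5,8,9,11a-octahydrocyclodeca[b]furan-4-yl (2S)-2-methylbutanoate
Product: 23 (3aR,4R,6E,10E,11aR)-6-formyl-10-(hydroxymethyl)-3-methylidene-2-oxo-2,3,3a,4,5,8,9,11a-octahydrocyclodeca[b]furan-4-yl (2S)-2-methylbutanoate
Conditions: HF·pyridine, pyridine, THF, 0 °C → rt
Reagents that add atoms: none
Why: Fluoride-mediated desilylation (Si–F bond formation) under buffered, mildly acidic conditions frees the C15 alcohol without affecting the enal, the two esters or the exo-methylene lactone.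

Compound list
1 | triethyl phosphonoacetate | CCOC(=O)CP(=O)(OCC)OCC | starting material
2 | (2E)-5-bromopent-2-ene | C/C=C/CCBr | starting material
3 | ethyl (5E)-2-(diethoxyphosphoryl)hept-5-enoate (racemic) | CCOC(=O)C(CC/C=C/C)P(=O)(OCC)OCC | intermediate
4 | (2E)-4,4-dimethoxybut-2-enal (fumaraldehyde mono(dimethyl acetal)) | COC(OC)/C=C/C=O | starting material
5 | ethyl (2E,4E)-6,6-dimethoxy-2-[(3E)-pent-3-en-1-yl]hexa-2,4-dienoate | CCOC(=O)/C(CC/C=C/C)=C/C=C/C(OC)OC | intermediate
6 | (2E,4E)-6,6-dimethoxy-2-[(3E)-pent-3-en-1-yl]hexa-2,4-dien-1-ol (dienol acetal, not isolated) | OC/C(CC/C=C/C)=C/C=C/C(OC)OC | intermediate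
7 | (2E,4E,8E)-5-(hydroxymethyl)deca-2,4,8-trienal | O=C/C=C/C=C(/CO)CC/C=C/C | intermediate
8 | (2E,4E,8E)-5-{[(tert-butyldiphenylsilyl)oxy]methyl}deca-2,4,8-trienal | O=C/C=C/C=C(/CO[Si](c1ccccc1)(c1ccccc1)C(C)(C)C)CC/C=C/C | intermediate
9 | 2-methylprop-2-en-1-ol (methallyl alcohol) | C=C(C)CO | starting material
10 | lithium 2-(lithiomethyl)prop-2-en-1-olate (dilithiated methallyl alcohol, not isolated) | [Li]CC(=C)CO[Li] | intermediate
11 | lithium 2-[(tributylstannyl)methyl]prop-2-en-1-olate (not isolated) | [Li]OCC(=C)C[Sn](CCCC)(CCCC)CCCC | intermediate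
12 | tributyl(2-{[(triethylsilyl)oxy]methyl}prop-2-en-1-yl)stannane | C=C(CO[Si](CC)(CC)CC)C[Sn](CCCC)(CCCC)CCCC | intermediate
13 | (4R,5E,7E,11E)-8-{[(tert-butyldiphenylsilyl)oxy]methyl}-2-{[(triethylsilyl)oxy]methyl}trideca-1,5,7,11-tetraen-4-ol | C=C(CO[Si](CC)(CC)CC)C[C@@H](O)/C=C/C=C(/CO[Si](c1ccccc1)(c1ccccc1)C(C)(C)C)CC/C=C/C | intermediate
14 | (4R,5E,7E,11E)-8-{[(tert-butyldiphenylsilyl)oxy]methyl}-4-[(4-methoxybenzyl)oxy]-2-{[(triethylsilyl)oxy]methyl}trideca-1,5,7,11-tetraene | C=C(CO[Si](CC)(CC)CC)C[C@@H](OCc1ccc(OC)cc1)/C=C/C=C(/CO[Si](c1ccccc1)(c1ccccc1)C(C)(C)C)CC/C=C/C | intermediate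
15 | 2-bromoprop-2-enoic acid (2-bromoacrylic acid) | C=C(Br)C(=O)O | starting material
16 | allylpalladium carboxylate of divalent palladium, drawn in its η1 form as the six-membered C6–Pd–O palladacycle (C7 R, C8 R; C6 equilibrating; further ligands on palladium omitted; not isolated) | C=C1C(=O)O[Pd]C(/C=C(/CO[Si](c2ccccc2)(c2ccccc2)C(C)(C)C)CC/C=C/C)[C@H]1[C@H](OCc3ccc(OC)cc3)CC(=C)CO[Si](CC)(CC)CC | intermediate
17 | (4R,5R)-5-[(1E,5E)-2-{[(tert-butyldiphenylsilyl)oxy]methyl}hepta-1,5-dien-1-yl]-4-[(1R)-1-[(4-methoxybenzyl)oxy]-3-{[(triethylsilyl)oxy]methyl}but-3-en-1-yl]-3-methylideneoxolan-2-one | C=C1C(=O)O[C@H](/C=C(/CO[Si](c2ccccc2)(c2ccccc2)C(C)(C)C)CC/C=C/C)[C@H]1[C@H](OCc3ccc(OC)cc3)CC(=C)CO[Si](CC)(CC)CC | intermediate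
18 | (4R,5R)-5-[(1E,5E)-2-{[(tert-butyldiphenylsilyl)oxy]methyl}hepta-1,5-dien-1-yl]-4-[(1R)-1-hydroxy-3-{[(triethylsilyl)oxy]methyl}but-3-en-1-yl]-3-methylideneoxolan-2-one | C=C1C(=O)O[C@H](/C=C(/CO[Si](c2ccccc2)(c2ccccc2)C(C)(C)C)CC/C=C/C)[C@H]1[C@H](O)CC(=C)CO[Si](CC)(CC)CC | intermediate
19 | (2S)-2-methylbutanoic acid | CC[C@H](C)C(=O)O | starting material
20 | (1R)-1-[(2R,3R)-2-[(1E,5E)-2-{[(tert-butyldiphenylsilyl)oxy]methyl}hepta-1,5-dien-1-yl]-4-methylidene-5-oxooxolan-3-yl]-3-{[(triethylsilyl)oxy]methyl}but-3-en-1-yl (2S)-2-methylbutanoate | C=C1C(=O)O[C@H](/C=C(/CO[Si](c2ccccc2)(c2ccccc2)C(C)(C)C)CC/C=C/C)[C@H]1[C@H](OC(=O)[C@@H](C)CC)CC(=C)CO[Si](CC)(CC)CC | intermediate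
21 | (3aR,4R,6E,10E,11aR)-10-{[(tert-butyldiphenylsilyl)oxy]methyl}-3-methylidene-2-oxo-6-{[(triethylsilyl)oxy]methyl}-2,3,3a,4,5,8,9,11a-octahydrocyclodeca[b]furan-4-yl (2S)-2-methylbutanoate | C=C1C(=O)O[C@@H]2/C=C(/CO[Si](c3ccccc3)(c3ccccc3)C(C)(C)C)CC/C=C(/CO[Si](CC)(CC)CC)C[C@@H](OC(=O)[C@@H](C)CC)[C@@H]12 | intermediate
22 | (3aR,4R,6E,10E,11aR)-10-{[(tert-butyldiphenylsilyl)oxy]methyl}-6-formyl-3-methylidene-2-oxo-2,3,3a,4,5,8,9,11a-octahydrocyclodeca[b]furan-4-yl (2S)-2-methylbutanoate | C=C1C(=O)O[C@@H]2/C=C(/CO[Si](c3ccccc3)(c3ccccc3)C(C)(C)C)CC/C=C(/C=O)C[C@@H](OC(=O)[C@@H](C)CC)[C@@H]12 | intermediate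
23 | (3aR,4R,6E,10E,11aR)-6-formyl-10-(hydroxymethyl)-3-methylidene-2-oxo-2,3,3a,4,5,8,9,11a-octahydrocyclodeca[b]furan-4-yl (2S)-2-methylbutanoate | C=C1C(=O)O[C@@H]2/C=C(/CO)CC/C=C(/C=O)C[C@@H](OC(=O)[C@@H](C)CC)[C@@H]12 | target

Total step count: 13. Longest linear sequence: 12 steps (steps 1–4 and 6–13); step 5 is a one-step side branch.

Steps most likely to fail

1. Step 8. Carbopalladation of the hindered internal diene may be slow, the allylpalladium intermediate may lose a β-hydrogen to give trienes, and facial discrimination next to C8 may be weak. The fallback keeps the simultaneous formation of both bonds but switches to a radical–polar sequence. Setting out from 14, oxidative carbolactonisation with malonic acid, Mn(OAc)3·2H2O and KOAc in AcOH at room temperature should give the C11-carboxy lactone F1: the malonate radical generated by trivalent manganese adds to C7, the allyl radical is oxidised to the cation, and a carboxyl group closes at C6. Decarboxylative Mannich methylenation of F1 (aq HCHO, Et2NH; then NaOAc, AcOH, heat) returns to the route at 17.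

2. Step 11. Closure of the ten-membered ring may lose out to intermolecular metathesis at the propenyl end, and the propagating alkylidene may be diverted to the conjugated exo-methylene. The fallback masks that alkene. Setting out from 20, conjugate addition of thiophenol (PhSH, cat. Et3N, THF) gives the phenylthiomethyl lactone F2. Ring-closing metathesis under more forcing conditions (second-generation Grubbs catalyst, toluene, 110 °C, high dilution) gives the macrocyclic sulfide F3. Oxidation with NaIO4 in MeOH/H2O gives the sulfoxide F4, whose thermal syn-elimination (toluene, 110 °C, CaCO3) regenerates the exo-methylene and returns to the route at 21.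

3. Step 6. Turnover and enantioface discrimination of the titanium catalyst may be poor with the functionalised 2-substituted stannane and the doubly unsaturated aldehyde. The fallback sets C8 by reduction instead. Setting out from 8 and 12, allylation promoted by BF3·OEt2 (CH2Cl2, −78 °C) gives the racemic alcohol F5, and oxidation with MnO2 (CH2Cl2) gives the dienone F6. Corey–Bakshi–Shibata reduction with (3aS)-1-methyl-3,3-diphenyltetrahydro-1H,3H-pyrrolo[1,2-c][1,3,2]oxazaborole and BH3·SMe2, the dienyl group acting as the large substituent, should set C8 as R and return to the route at 13.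

Further compounds
F1 | step 8 | (4R,5R)-5-[(1E,5E)-2-{[(tert-butyldiphenylsilyl)oxy]methyl}hepta-1,5-dien-1-yl]-4-[(1R)-1-[(4-methoxybenzyl)oxy]-3-{[(triethylsilyl)oxy]methyl}but-3-en-1-yl]-2-oxooxolane-3-carboxylic acid (C11 epimers) | O=C(O)C1C(=O)O[C@H](/C=C(/CO[Si](c2ccccc2)(c2ccccc2)C(C)(C)C)CC/C=C/C)[C@H]1[C@H](OCc3ccc(OC)cc3)CC(=C)CO[Si](CC)(CC)CC
F2 | step 11 | thiophenol adduct of 20 carrying CH2SPh at C11 (C11 epimers) | C(Sc3ccccc3)C1C(=O)O[C@H](/C=C(/CO[Si](c2ccccc2)(c2ccccc2)C(C)(C)C)CC/C=C/C)[C@H]1[C@H](OC(=O)[C@@H](C)CC)CC(=C)CO[Si](CC)(CC)CC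
F3 | step 11 | macrocyclic analogue of 21 carrying CH2SPh at C11 in place of the exo-methylene (C11 epimers) | C(Sc4ccccc4)C1C(=O)O[C@@H]2/C=C(/CO[Si](c3ccccc3)(c3ccccc3)C(C)(C)C)CC/C=C(/CO[Si](CC)(CC)CC)C[C@@H](OC(=O)[C@@H](C)CC)[C@@H]12
F4 | step 11 | sulfoxide of F3 carrying CH2S(O)Ph at C11 (epimers at C11 and sulfur) | C(S(=O)c4ccccc4)C1C(=O)O[C@@H]2/C=C(/CO[Si](c3ccccc3)(c3ccccc3)C(C)(C)C)CC/C=C(/CO[Si](CC)(CC)CC)C[C@@H](OC(=O)[C@@H](C)CC)[C@@H]12
F5 | step 6 | racemic (5E,7E,11E)-8-{[(tert-butyldiphenylsilyl)oxy]methyl}-2-{[(triethylsilyl)oxy]methyl}trideca-1,5,7,11-tetraen-4-ol | C=C(CO[Si](CC)(CC)CC)CC(O)/C=C/C=C(/CO[Si](c1ccccc1)(c1ccccc1)C(C)(C)C)CC/C=C/C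
F6 | step 6 | (5E,7E,11E)-8-{[(tert-butyldiphenylsilyl)oxy]methyl}-2-{[(triethylsilyl)oxy]methyl}trideca-1,5,7,11-tetraen-4-one | C=C(CO[Si](CC)(CC)CC)CC(=O)/C=C/C=C(/CO[Si](c1ccccc1)(c1ccccc1)C(C)(C)C)CC/C=C/C
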